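**Retrosynthetic overview**

1. The strategy rests on upper C4. It is bonded to C5′ of the central arene, which carries OMe at C4′ (ortho) and oxygen at C2′ (para), so a C4 benzylic cation is strongly stabilised; C4a of the upper ring A lies ortho to O1 and para to the C7 oxygen of a resorcinol diether and can capture it.
2. Disconnections: global O-debenzylation; C4–C4a (upper pyran ring, closed last by Friedel–Crafts alkylation from carbinol 29); ArO–CH2 (Mitsunobu of diol 27 with 3-benzyloxyphenol).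
3. Upper C3–C4: an Evans syn-aldol of arylacetyl imide 24 with isoflavan aldehyde 21 sets upper C3 and gives the carbinol directly. It is preferred to adding an aryllithium to an α-aryl-β-aryloxy aldehyde, which is prone to epimerisation and β-elimination of phenoxide.
4. Lower isoflavan 21: Evans benzylation of imide 14 with bromide 11 sets lower C3; LiBH4, MOM removal, Mitsunobu ring closure and Br→CHO follow.
5. Both arylacetic acids (5 and its 5-bromo derivative 6) come from 2-hydroxy-4-methoxybenzaldehyde. Ring order: lower pyran ring (step 13), then upper pyran ring (step 19).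

Key step: step 19

Assumption: CIP analysis of the given SMILES gives (3S,4R), i.e. 3,4-trans, for the upper chroman and (3S) for the lower chroman. "Chroman" means 3,4-dihydro-2H-1-benzopyran. Precursor 29 is carried as a single carbinol epimer, which is immaterial because that centre is ionised in step 19. Compounds 1, 7, 12, 22 and 28 are commercial.

**Route**

Step 1
Reactants: 1 2-hydroxy-4-methoxybenzaldehyde
Product: 2 2-(benzyloxy)-4-methoxybenzaldehyde
Conditions: BnBr, K2CO3, DMF, 60 °C
Reagents that add atoms: benzyl bromide, BrCc1ccccc1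
Why: Williamson etherification of the only phenol; the aldehyde is inert to carbonate.

Step 2
Reactants: 2 2-(benzyloxy)-4-methoxybenzaldehyde
Product: 4 2-[2-(benzyloxy)-4-methoxyphenyl]acetonitrile, via vinylformamide 3 (not isolated)
Conditions: TosMIC, t-BuOK, DME, −50 °C; then MeOH, reflux
Reagents that add atoms: tosylmethyl isocyanide, Cc1ccc(cc1)S(=O)(=O)C[N+]#[C-]
Why: van Leusen reductive cyanation: the TosMIC anion adds to the aldehyde and the oxazoline opens to 3, which on methanolysis loses the formyl group and sulfinate to give the one-carbon-homologated nitrile.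

Step 3
Reactants: 4 2-[2-(benzyloxy)-4-methoxyphenyl]acetonitrile
Product: 5 2-[2-(benzyloxy)-4-methoxyphenyl]acetic acid
Conditions: KOH, EtOH–H2O, reflux; then aq. HCl
Reagents that add atoms: water, O; potassium hydroxide, [K+].[OH-]
Why: Alkaline nitrile hydrolysis; the benzyl and methyl aryl ethers are inert to aqueous base.

Step 4
Reactants: 5 2-[2-(benzyloxy)-4-methoxyphenyl]acetic acid
Product: 6 2-[2-(benzyloxy)-5-bromo-4-methoxyphenyl]acetic acid
Conditions: NBS (1.0 equiv), MeCN, 0 °C, dark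
Reagents that add atoms: N-bromosuccinimide, O=C1CCC(=O)N1Br
Why: Electrophilic aromatic bromination at C5, the only unhindered position activated by both oxygens (para to OBn, ortho to OMe; C3 lies between the two alkoxy groups); ionic conditions spare the benzylic CH2 groups.

Step 5
Reactants: 7 2,4-dihydroxybenzaldehyde
Product: 8 4-(benzyloxy)-2-hydroxybenzaldehyde
Conditions: BnBr (1.0 equiv), NaHCO3, KI (cat.), MeCN, reflux
Reagents that add atoms: benzyl bromide, BrCc1ccccc1
Why: Regioselective Williamson etherification: the 4-OH is the more acidic and accessible phenol, while the 2-OH is held in a hydrogen bond to the formyl group and is not ionised by hydrogencarbonate.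

Step 6
Reactants: 8 4-(benzyloxy)-2-hydroxybenzaldehyde
Product: 9 4-(benzyloxy)-2-(methoxymethoxy)benzaldehyde
Conditions: MOMCl, i-Pr2NEt, CH2Cl2, 0 °C to rt
Reagents that add atoms: chloromethyl methyl ether, COCCl
Why: MOM acetal protection of the remaining phenol, orthogonal to the benzyl ethers that are kept to the end.

Step 7
Reactants: 9 4-(benzyloxy)-2-(methoxymethoxy)benzaldehyde
Product: 10 [4-(benzyloxy)-2-(methoxymethoxy)phenyl]methanol
Conditions: NaBH4, MeOH–THF, 0 °C
Reagents that add atoms: none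
Why: Borohydride reduction of the aldehyde; acetal and ethers are untouched.

Step 8
Reactants: 10 [4-(benzyloxy)-2-(methoxymethoxy)phenyl]methanol
Product: 11 4-(benzyloxy)-1-(bromomethyl)-2-(methoxymethoxy)benzene
Conditions: CBr4, PPh3, CH2Cl2, 0 °C; filtered through Et3N-washed silica and used at once
Reagents that add atoms: carbon tetrabromide, BrC(Br)(Br)Br
Why: Appel bromination under neutral conditions that spare the MOM acetal; the electron-rich benzylic bromide is not stored.

Step 9
Reactants: 6 2-[2-(benzyloxy)-5-bromo-4-methoxyphenyl]acetic acid; 12 (S)-4-benzyloxazolidin-2-one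
Product: 14 (4S)-4-benzyl-3-{2-[2-(benzyloxy)-5-bromo-4-methoxyphenyl]acetyl}oxazolidin-2-one, via mixed pivalic anhydride 13 (not isolated)
Conditions: PivCl, Et3N, THF, −20 °C; then 12, LiCl, −20 °C to rt
Reagents that add atoms: pivaloyl chloride, CC(C)(C)C(Cl)=O (its atoms are in intermediate 13 only)
Why: N-acylation of the Evans auxiliary through the mixed anhydride (LiCl/Et3N protocol); the oxazolidinone attacks the unhindered arylacetyl carbonyl and not the pivaloyl one.

Step 10
Reactants: 14 (4S)-4-benzyl-3-{2-[2-(benzyloxy)-5-bromo-4-methoxyphenyl]acetyl}oxazolidin-2-one; 11 4-(benzyloxy)-1-(bromomethyl)-2-(methoxymethoxy)benzene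
Product: 16 (4S)-4-benzyl-3-{(2S)-2-[2-(benzyloxy)-5-bromo-4-methoxyphenyl]-3-[4-(benzyloxy)-2-(methoxymethoxy)phenyl]propanoyl}oxazolidin-2-one, via sodium Z-enolate 15 (not isolated)
Conditions: NaHMDS, THF, −78 °C; then 11, −78 to −40 °C
Reagents that add atoms: sodium bis(trimethylsilyl)amide, C[Si](C)(C)N([Na])[Si](C)(C)C (Na is in intermediate 15 only)
Why: Evans asymmetric alkylation: the chelated Z-enolate is benzylated on the face opposite the auxiliary benzyl group, which should set the (2S) centre that becomes lower C3 (S).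

Step 11
Reactants: 16 alkylated (4S)-imide
Product: 17 (2S)-2-[2-(benzyloxy)-5-bromo-4-methoxyphenyl]-3-[4-(benzyloxy)-2-(methoxymethoxy)phenyl]propan-1-ol
Conditions: LiBH4, MeOH (1 equiv), THF, 0 °C
Reagents that add atoms: none
Why: Reductive cleavage of the N-acyl oxazolidinone at the exocyclic carbonyl; the conditions are not basic enough to epimerise the α-aryl centre and leave ArBr, MOM and Bn intact.

Step 12
Reactants: 17 (2S)-propan-1-ol with MOM ether
Product: 18 5-(benzyloxy)-2-{(2S)-2-[2-(benzyloxy)-5-bromo-4-methoxyphenyl]-3-hydroxypropyl}phenol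
Conditions: HCl (cat.), MeOH, 50 °C
Reagents that add atoms: none
Why: Acid-catalysed transacetalisation removes the MOM group into the methanol solvent; benzyl ethers, aryl bromide and primary alcohol are stable.

Step 13
Reactants: 18 phenol–alcohol
Product: 19 (3S)-7-(benzyloxy)-3-[2-(benzyloxy)-5-bromo-4-methoxyphenyl]chroman
Conditions: PPh3, DIAD, THF, 0 °C to rt
Reagents that add atoms: none
Why: Intramolecular Mitsunobu etherification (6-exo-tet attack of the phenol on the primary oxyphosphonium) closes the lower pyran ring; the stereocentre is not at the reacting carbon.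

Step 14
Reactants: 19 (3S)-isoflavan bromide
Product: 21 4-(benzyloxy)-5-[(3S)-7-(benzyloxy)chroman-3-yl]-2-methoxybenzaldehyde, via aryllithium 20 (not isolated)
Conditions: n-BuLi, THF, −78 °C; then DMF, −78 to 0 °C; H2O
Reagents that add atoms: N,N-dimethylformamide, CN(C)C=O; n-butyllithium, [Li]CCCC (Li is in intermediate 20 only)
Why: Bromine–lithium exchange, faster than any deprotonation at −78 °C and assisted by the ortho methoxy group, followed by Bouveault formylation with DMF.

Step 15
Reactants: 5 2-[2-(benzyloxy)-4-methoxyphenyl]acetic acid; 22 (R)-4-benzyloxazolidin-2-one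
Product: 24 (4R)-4-benzyl-3-{2-[2-(benzyloxy)-4-methoxyphenyl]acetyl}oxazolidin-2-one, via mixed pivalic anhydride 23 (not isolated)
Conditions: PivCl, Et3N, THF, −20 °C; then 22, LiCl, −20 °C to rt
Reagents that add atoms: pivaloyl chloride, CC(C)(C)C(Cl)=O (its atoms are in intermediate 23 only)
Why: Mixed-anhydride N-acylation of the Evans auxiliary, as in step 9.

Step 16
Reactants: 24 (4R)-arylacetyl imide; 21 isoflavan aldehyde
Product: 26 (4R)-4-benzyl-3-[(2R,3R)-2-[2-(benzyloxy)-4-methoxyphenyl]-3-{4-(benzyloxy)-5-[(3S)-7-(benzyloxy)chroman-3-yl]-2-methoxyphenyl}-3-hydroxypropanoyl]oxazolidin-2-one, via boron Z-enolate 25 (not isolated)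
Conditions: Bu2BOTf, i-Pr2NEt, CH2Cl2, −78 to 0 °C; then 21, −78 to 0 °C; pH 7 buffer, MeOH, 30% H2O2, 0 °C
Reagents that add atoms: dibutylboron triflate, CCCCB(CCCC)OS(=O)(=O)C(F)(F)F (boron and butyl groups are in intermediate 25 only)
Why: Evans syn-aldol: the Z-boron enolate reacts through a Zimmerman–Traxler chair in which the (R)-auxiliary dictates the enolate face, which should give the (2R,3R) syn adduct; C2 becomes upper C3 and the carbinol configuration does not matter.

Step 17
Reactants: 26 syn-aldol adduct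
Product: 27 (1R,2S)-2-[2-(benzyloxy)-4-methoxyphenyl]-1-{4-(benzyloxy)-5-[(3S)-7-(benzyloxy)chroman-3-yl]-2-methoxyphenyl}propane-1,3-diol
Conditions: LiBH4, MeOH (1 equiv), THF, 0 °C
Reagents that add atoms: none
Why: Reductive removal of the auxiliary from a β-hydroxy imide gives the 1,3-diol; fast hydride delivery at 0 °C should outpace retro-aldol cleavage.

Step 18
Reactants: 27 1,3-diol; 28 3-(benzyloxy)phenol
Product: 29 (1R,2S)-2-[2-(benzyloxy)-4-methoxyphenyl]-1-{4-(benzyloxy)-5-[(3S)-7-(benzyloxy)chroman-3-yl]-2-methoxyphenyl}-3-[3-(benzyloxy)phenoxy]propan-1-ol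
Conditions: 28 (1.2 equiv), PPh3, DIAD, THF, 0 °C to rt
Reagents that add atoms: none
Why: Mitsunobu etherification, chemoselective for the primary alcohol because the hindered secondary benzylic alcohol forms its oxyphosphonium much more slowly; C2 is not at the reacting carbon.

Step 19
Reactants: 29 benzylic carbinol precursor
Product: 31 (3S,4R)-7-(benzyloxy)-3-[2-(benzyloxy)-4-methoxyphenyl]-4-{4-(benzyloxy)-5-[(3S)-7-(benzyloxy)chroman-3-yl]-2-methoxyphenyl}chroman, via benzylic cation 30 (not isolated)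
Conditions: BF3·OEt2 (0.3 equiv), 4 Å MS, CH2Cl2 (0.005 M), −78 to −20 °C; Et3N quench
Reagents that add atoms: none
Why: BF3 assists loss of the hydroxyl from 29 to give cation 30, delocalised into the central arene through its ortho methoxy and para benzyloxy groups; the carbon of the tethered 3-benzyloxyphenoxy ring that is ortho to the tether oxygen and para to OBn attacks it, and the Wheland intermediate rearomatises. The closest known reaction type is the acid-mediated intramolecular Friedel–Crafts cycloalkylation of aryl ethers by stabilised benzylic cations, which gives 4-arylchromans and 1-aryltetralins. The pyran ring closes as a six-membered cycloalkylation, endo with respect to the arene C4a=C8a bond, forming C4–C4a. The new C4 centre is controlled by the existing C3 centre: in the half-chair transition state the C3 aryl is pseudo-equatorial and the planar cation presents the face that places the central arene anti to it, which should give the 3,4-trans (3S,4R) product, also expected to be the more stable isomer; the carbinol configuration of 29 is erased on ionisation. The step needs closure para to OBn and not at the carbon between the two oxygens, secured by steric shielding of that carbon, and closure faster than loss of H-3 or intermolecular alkylation, secured by the nucleophilic resorcinol diether, low temperature and high dilution.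

Step 20
Reactants: 31 tetra-O-benzyl ether
Product: 32 (3S,4R)-3-(2-hydroxy-4-methoxyphenyl)-4-{4-hydroxy-5-[(3S)-7-hydroxychroman-3-yl]-2-methoxyphenyl}chroman-7-ol
Conditions: H2 (1 atm), 10% Pd/C, THF–MeOH, rt
Reagents that add atoms: none
Why: Catalytic hydrogenolysis cleaves the four benzyl aryl ethers; the molecule has no other reducible group and the C4–aryl and ring C–O bonds are not hydrogenolysed.

**Compound list**

1 | 2-hydroxy-4-methoxybenzaldehyde | COc1ccc(C=O)c(O)c1 | starting material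
2 | 2-(benzyloxy)-4-methoxybenzaldehyde | COc1ccc(C=O)c(OCc2ccccc2)c1 | intermediate
3 | N-{2-[2-(benzyloxy)-4-methoxyphenyl]-1-tosylethenyl}formamide | COc1ccc(C=C(NC=O)S(=O)(=O)c2ccc(C)cc2)c(OCc2ccccc2)c1 | intermediate (not isolated)
4 | 2-[2-(benzyloxy)-4-methoxyphenyl]acetonitrile | COc1ccc(CC#N)c(OCc2ccccc2)c1 | intermediate
5 | 2-[2-(benzyloxy)-4-methoxyphenyl]acetic acid | COc1ccc(CC(=O)O)c(OCc2ccccc2)c1 | intermediate
6 | 2-[2-(benzyloxy)-5-bromo-4-methoxyphenyl]acetic acid | COc1cc(OCc2ccccc2)c(CC(=O)O)cc1Br | intermediate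
7 | 2,4-dihydroxybenzaldehyde | O=Cc1ccc(O)cc1O | starting material
8 | 4-(benzyloxy)-2-hydroxybenzaldehyde | O=Cc1ccc(OCc2ccccc2)cc1O | intermediate
9 | 4-(benzyloxy)-2-(methoxymethoxy)benzaldehyde | COCOc1cc(OCc2ccccc2)ccc1C=O | intermediate
10 | [4-(benzyloxy)-2-(methoxymethoxy)phenyl]methanol | COCOc1cc(OCc2ccccc2)ccc1CO | intermediate
11 | 4-(benzyloxy)-1-(bromomethyl)-2-(methoxymethoxy)benzene | COCOc1cc(OCc2ccccc2)ccc1CBr | intermediate
12 | (S)-4-benzyloxazolidin-2-one | O=C1N[C@@H](Cc2ccccc2)CO1 | starting material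
13 | 2-[2-(benzyloxy)-5-bromo-4-methoxyphenyl]acetic pivalic anhydride | COc1cc(OCc2ccccc2)c(CC(=O)OC(=O)C(C)(C)C)cc1Br | intermediate (not isolated)
14 | (4S)-4-benzyl-3-{2-[2-(benzyloxy)-5-bromo-4-methoxyphenyl]acetyl}oxazolidin-2-one | COc1cc(OCc2ccccc2)c(CC(=O)N2[C@@H](Cc3ccccc3)COC2=O)cc1Br | intermediate
15 | sodium (Z)-enolate of 14 | COc1cc(OCc2ccccc2)c(/C=C(\O[Na])N2[C@@H](Cc3ccccc3)COC2=O)cc1Br | intermediate (not isolated)
16 | (4S)-4-benzyl-3-{(2S)-2-[2-(benzyloxy)-5-bromo-4-methoxyphenyl]-3-[4-(benzyloxy)-2-(methoxymethoxy)phenyl]propanoyl}oxazolidin-2-one | COc1cc(OCc2ccccc2)c([C@H](Cc2ccc(OCc3ccccc3)cc2OCOC)C(=O)N2[C@@H](Cc3ccccc3)COC2=O)cc1Br | intermediate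
17 | (2S)-2-[2-(benzyloxy)-5-bromo-4-methoxyphenyl]-3-[4-(benzyloxy)-2-(methoxymethoxy)phenyl]propan-1-ol | COc1cc(OCc2ccccc2)c([C@H](Cc2ccc(OCc3ccccc3)cc2OCOC)CO)cc1Br | intermediate
18 | 5-(benzyloxy)-2-{(2S)-2-[2-(benzyloxy)-5-bromo-4-methoxyphenyl]-3-hydroxypropyl}phenol | COc1cc(OCc2ccccc2)c([C@H](Cc2ccc(OCc3ccccc3)cc2O)CO)cc1Br | intermediate
19 | (3S)-7-(benzyloxy)-3-[2-(benzyloxy)-5-bromo-4-methoxyphenyl]chroman | COc1cc(OCc2ccccc2)c([C@H]2COc3cc(OCc4ccccc4)ccc3C2)cc1Br | intermediate
20 | {4-(benzyloxy)-5-[(3S)-7-(benzyloxy)chroman-3-yl]-2-methoxyphenyl}lithium | COc1cc(OCc2ccccc2)c([C@H]2COc3cc(OCc4ccccc4)ccc3C2)cc1[Li] | intermediate (not isolated)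
21 | 4-(benzyloxy)-5-[(3S)-7-(benzyloxy)chroman-3-yl]-2-methoxybenzaldehyde | COc1cc(OCc2ccccc2)c([C@H]2COc3cc(OCc4ccccc4)ccc3C2)cc1C=O | intermediate
22 | (R)-4-benzyloxazolidin-2-one | O=C1N[C@H](Cc2ccccc2)CO1 | starting material
23 | 2-[2-(benzyloxy)-4-methoxyphenyl]acetic pivalic anhydride | COc1ccc(CC(=O)OC(=O)C(C)(C)C)c(OCc2ccccc2)c1 | intermediate (not isolated)
24 | (4R)-4-benzyl-3-{2-[2-(benzyloxy)-4-methoxyphenyl]acetyl}oxazolidin-2-one | COc1ccc(CC(=O)N2[C@H](Cc3ccccc3)COC2=O)c(OCc2ccccc2)c1 | intermediate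
25 | dibutylboron (Z)-enolate of 24 | COc1ccc(/C=C(\OB(CCCC)CCCC)N2[C@H](Cc3ccccc3)COC2=O)c(OCc2ccccc2)c1 | intermediate (not isolated)
26 | (4R)-4-benzyl-3-[(2R,3R)-2-[2-(benzyloxy)-4-methoxyphenyl]-3-{4-(benzyloxy)-5-[(3S)-7-(benzyloxy)chroman-3-yl]-2-methoxyphenyl}-3-hydroxypropanoyl]oxazolidin-2-one | COc1ccc([C@H]([C@@H](O)c2cc([C@H]5COc6cc(OCc7ccccc7)ccc6C5)c(OCc5ccccc5)cc2OC)C(=O)N2[C@H](Cc3ccccc3)COC2=O)c(OCc2ccccc2)c1 | intermediate
27 | (1R,2S)-2-[2-(benzyloxy)-4-methoxyphenyl]-1-{4-(benzyloxy)-5-[(3S)-7-(benzyloxy)chroman-3-yl]-2-methoxyphenyl}propane-1,3-diol | COc1ccc([C@H]([C@@H](O)c2cc([C@H]5COc6cc(OCc7ccccc7)ccc6C5)c(OCc5ccccc5)cc2OC)CO)c(OCc2ccccc2)c1 | intermediate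
28 | 3-(benzyloxy)phenol | Oc1cccc(OCc2ccccc2)c1 | starting material
29 | (1R,2S)-2-[2-(benzyloxy)-4-methoxyphenyl]-1-{4-(benzyloxy)-5-[(3S)-7-(benzyloxy)chroman-3-yl]-2-methoxyphenyl}-3-[3-(benzyloxy)phenoxy]propan-1-ol | COc1ccc([C@H]([C@@H](O)c2cc([C@H]5COc6cc(OCc7ccccc7)ccc6C5)c(OCc5ccccc5)cc2OC)COc2cccc(OCc3ccccc3)c2)c(OCc2ccccc2)c1 | intermediate
30 | benzylic cation from 29 (C1 cation, C2 still S) | COc1ccc([C@H]([CH+]c2cc([C@H]5COc6cc(OCc7ccccc7)ccc6C5)c(OCc5ccccc5)cc2OC)COc2cccc(OCc3ccccc3)c2)c(OCc2ccccc2)c1 | intermediate (not isolated)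
31 | (3S,4R)-7-(benzyloxy)-3-[2-(benzyloxy)-4-methoxyphenyl]-4-{4-(benzyloxy)-5-[(3S)-7-(benzyloxy)chroman-3-yl]-2-methoxyphenyl}chroman | COc1ccc([C@H]2COc3cc(OCc4ccccc4)ccc3[C@@H]2c2cc([C@H]5COc6cc(OCc7ccccc7)ccc6C5)c(OCc5ccccc5)cc2OC)c(OCc2ccccc2)c1 | intermediate
32 | (3S,4R)-3-(2-hydroxy-4-methoxyphenyl)-4-{4-hydroxy-5-[(3S)-7-hydroxychroman-3-yl]-2-methoxyphenyl}chroman-7-ol (CNP0152030.1) | COc1ccc([C@H]2COc3cc(O)ccc3[C@@H]2c2cc([C@H]3COc4cc(O)ccc4C3)c(O)cc2OC)c(O)c1 | target

**Step count**

Total: 20 steps. Longest linear sequence: 15 steps (steps 1–4, 9–14, 16–20).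

**Steps most likely to fail**

Step 19 (cationic ring closure). The cation may lose H-3 to give the conjugated alkene, and reversible reprotonation would erode the C3 configuration. The ortho benzyloxy oxygen of the C3 aryl may capture the cation, leading to debenzylative dihydrobenzofuran closure. Closure at the carbon between the two oxygens and intermolecular alkylation are further leaks. Fallback: the cation precursor is changed so that ionisation is irreversible and free of protic acid. Setting out from 29, acetylation (Ac2O, pyridine, DMAP, CH2Cl2, 0 °C) should give the benzylic acetate F1. Treating F1 with TMSOTf and 2,6-di-tert-butyl-4-methylpyridine in CH2Cl2 at −78 °C should generate cation 30 under buffered, aprotic conditions, so that no acid is available to reprotonate an alkene. The route is rejoined at 31.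

Step 16 (aldol). Addition of the stabilised arylacetyl boron enolate to a hindered, electron-rich aldehyde may be slow or reversible, retro-aldol cleavage may occur on work-up, and facial selectivity may erode. Fallback: the C1–aryl bond is made by aryllithium addition instead, and upper C3 is set by alkylation. Phenol 28 is converted (NaH, ClCH2SMe, NaI, DMF) into 1-(benzyloxy)-3-[(methylsulfanyl)methoxy]benzene F2, and SO2Cl2 in CH2Cl2 at 0 °C should give 1-(benzyloxy)-3-(chloromethoxy)benzene F3. Setting out from 24, NaHMDS (THF, −78 °C) gives the sodium Z-enolate F4, which is alkylated with F3 to the (2S)-imide F5. The same (R)-auxiliary serves because alkylation uses the enolate face opposite to the aldol and the electrophile now supplies C2 instead of C4. LiBH4 gives the (2R)-alcohol F6, and buffered Dess–Martin oxidation gives the (2S)-aldehyde F7, used at once. Aryllithium 20 (from 19 as in step 14, without DMF) is added at −78 °C. This comes back to the route at 29, formed together with its C1 epimer F8; both give cation 30 in step 19.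

Step 18 (Mitsunobu on the diol). The secondary benzylic hydroxyl may be activated in competition (substitution at C1 or oxetane closure), and the electron-rich carbinol may ionise during purification. Fallback: the carbinol is masked before the primary alcohol is released. Setting out from 26, TBSOTf and 2,6-lutidine (CH2Cl2, −78 to 0 °C) give the silyl ether F9, and LiBH4 gives the primary alcohol F10. Mitsunobu etherification with 28 (PPh3, DIAD) gives the aryl ether F11, and TBAF in THF comes back to the route at 29.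

**Further compounds**

F1 | step 19 | (1R,2S)-2-[2-(benzyloxy)-4-methoxyphenyl]-1-{4-(benzyloxy)-5-[(3S)-7-(benzyloxy)chroman-3-yl]-2-methoxyphenyl}-3-[3-(benzyloxy)phenoxy]propyl acetate | COc1ccc([C@H]([C@@H](OC(C)=O)c2cc([C@H]5COc6cc(OCc7ccccc7)ccc6C5)c(OCc5ccccc5)cc2OC)COc2cccc(OCc3ccccc3)c2)c(OCc2ccccc2)c1
F2 | step 16 | 1-(benzyloxy)-3-[(methylsulfanyl)methoxy]benzene | CSCOc1cccc(OCc2ccccc2)c1
F3 | step 16 | 1-(benzyloxy)-3-(chloromethoxy)benzene | ClCOc1cccc(OCc2ccccc2)c1
F4 | step 16 | sodium (Z)-enolate of 24 | COc1ccc(/C=C(\O[Na])N2[C@H](Cc3ccccc3)COC2=O)c(OCc2ccccc2)c1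
F5 | step 16 | (4R)-4-benzyl-3-{(2S)-2-[2-(benzyloxy)-4-methoxyphenyl]-3-[3-(benzyloxy)phenoxy]propanoyl}oxazolidin-2-one | COc1ccc([C@H](C(=O)N2[C@H](Cc3ccccc3)COC2=O)COc2cccc(OCc3ccccc3)c2)c(OCc2ccccc2)c1
F6 | step 16 | (2R)-2-[2-(benzyloxy)-4-methoxyphenyl]-3-[3-(benzyloxy)phenoxy]propan-1-ol | COc1ccc([C@H](CO)COc2cccc(OCc3ccccc3)c2)c(OCc2ccccc2)c1
F7 | step 16 | (2S)-2-[2-(benzyloxy)-4-methoxyphenyl]-3-[3-(benzyloxy)phenoxy]propanal | COc1ccc([C@H](C=O)COc2cccc(OCc3ccccc3)c2)c(OCc2ccccc2)c1
F8 | step 16 | (1S,2S)-2-[2-(benzyloxy)-4-methoxyphenyl]-1-{4-(benzyloxy)-5-[(3S)-7-(benzyloxy)chroman-3-yl]-2-methoxyphenyl}-3-[3-(benzyloxy)phenoxy]propan-1-ol | COc1ccc([C@H]([C@H](O)c2cc([C@H]5COc6cc(OCc7ccccc7)ccc6C5)c(OCc5ccccc5)cc2OC)COc2cccc(OCc3ccccc3)c2)c(OCc2ccccc2)c1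
F9 | step 18 | (4R)-4-benzyl-3-[(2R,3R)-2-[2-(benzyloxy)-4-methoxyphenyl]-3-{4-(benzyloxy)-5-[(3S)-7-(benzyloxy)chroman-3-yl]-2-methoxyphenyl}-3-(tert-butyldimethylsilyloxy)propanoyl]oxazolidin-2-one | COc1ccc([C@H]([C@@H](O[Si](C)(C)C(C)(C)C)c2cc([C@H]5COc6cc(OCc7ccccc7)ccc6C5)c(OCc5ccccc5)cc2OC)C(=O)N2[C@H](Cc3ccccc3)COC2=O)c(OCc2ccccc2)c1
F10 | step 18 | (2S,3R)-2-[2-(benzyloxy)-4-methoxyphenyl]-3-{4-(benzyloxy)-5-[(3S)-7-(benzyloxy)chroman-3-yl]-2-methoxyphenyl}-3-(tert-butyldimethylsilyloxy)propan-1-ol | COc1ccc([C@H]([C@@H](O[Si](C)(C)C(C)(C)C)c2cc([C@H]5COc6cc(OCc7ccccc7)ccc6C5)c(OCc5ccccc5)cc2OC)CO)c(OCc2ccccc2)c1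
F11 | step 18 | tert-butyldimethylsilyl ether of 29 at the (1R)-carbinol | COc1ccc([C@H]([C@@H](O[Si](C)(C)C(C)(C)C)c2cc([C@H]5COc6cc(OCc7ccccc7)ccc6C5)c(OCc5ccccc5)cc2OC)COc2cccc(OCc3ccccc3)c2)c(OCc2ccccc2)c1
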